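**Retrosynthetic overview**

- Feature: ring B carries C(CH3)2 between two oxygen-bearing carbons, which is a dimethylmalonyl unit. Its other three carbons plus the bridging CH2 are a butan-2-one, and the ring A phenol oxygen ortho to the bridge can hold that ketone as an aryl enol ether.
- Target 12 ⇒ trione 10 by removing the ring B acetyl (enol O-acetylation, then O-to-C shift). 10 ⇒ xanthene-1,3-dione 9 by tying the ring A phenol onto ring B as an aryl vinylogous ester.
- 9 ⇒ 2-methyl-4H-chromene 6 + dimethylmalonyl dichloride 7: two C–C bonds, from chromene C3 and from the 2-methyl carbon to the two acyl carbons ([3+3], closes ring B).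
- 6 ⇒ 2,6-dihydroxy-4-methoxyacetophenone 1 + methyl vinyl ketone 2 (ring-carbon conjugate addition, ketalisation, loss of methanol, acetate on the remaining phenol).
- Ring order: temporary pyran ring (steps 1–2), ring B (step 4), pyran ring opened (step 5); ring A is bought.

Key step: step 4

Remark on the chemistry: the target is achiral and is drawn as one tautomer of an enolised 2-acylcyclohexane-1,3,5-trione; 10, 11 and 12 are each written as one tautomer. Ring A is the aromatic ring, ring B the trione ring.

**Route**

Step 1
Reactants: 1 2,6-dihydroxy-4-methoxyacetophenone; 2 methyl vinyl ketone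
Product: 4 rac-1-(7-hydroxy-2,5-dimethoxy-2-methyl-3,4-dihydro-2H-chromen-8-yl)ethanone, via aryl butanone 3 (not isolated)
Conditions: 1 (1.1 equiv), 2 (1.0 equiv), HC(OMe)3 (1.5 equiv), H2SO4 (cat.), MeOH, 0 °C → 40 °C
Reagents that add atoms: trimethyl orthoformate, COC(OC)OC; methanol, CO (solvent; either supplies the ketal OCH3)
Why: Acid-catalysed Friedel–Crafts-type conjugate (Michael) addition of the ring carbon between the hydroxyl and the methoxyl to methyl vinyl ketone should give ketone 3, which the neighbouring phenol and methanol trap as the cyclic mixed ketal (the reaction type used to make 2-methoxy-2-methylchromans from electron-rich phenols), the ketal carbon being formed racemic and removed in step 2.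

Step 2
Reactants: 4 rac-1-(7-hydroxy-2,5-dimethoxy-2-methyl-3,4-dihydro-2H-chromen-8-yl)ethanone
Product: 5 1-(7-hydroxy-5-methoxy-2-methyl-4H-chromen-8-yl)ethanone
Conditions: pyridinium p-toluenesulfonate (5 mol%), toluene, 110 °C, MeOH distilled off; Et3N quench
Reagents that add atoms: none
Why: Acid-catalysed elimination of methanol from a ketal to the enol ether (the general ketal-to-enol-ether conversion), driven by removal of methanol, should give the endocyclic trisubstituted enol ether as the thermodynamic product.

Step 3
Reactants: 5 1-(7-hydroxy-5-methoxy-2-methyl-4H-chromen-8-yl)ethanone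
Product: 6 8-acetyl-5-methoxy-2-methyl-4H-chromen-7-yl acetate
Conditions: Ac2O (1.5 equiv), pyridine, 4-(dimethylamino)pyridine (DMAP, cat.), CH2Cl2, rt
Reagents that add atoms: acetic anhydride, CC(=O)OC(C)=O
Why: DMAP-catalysed O-acetylation of the chelated phenol leaves the base-stable enol ether untouched; the acetate blocks phenol acylation in step 4 and twists the acetyl group out of conjugation, so the ring oxygen lone pair stays available to the enol ether.

Step 4
Reactants: 6 8-acetyl-5-methoxy-2-methyl-4H-chromen-7-yl acetate; 7 dimethylmalonyl dichloride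
Product: 9 5-acetyl-8-methoxy-2,2-dimethyl-1,3-dioxo-2,3,4,9-tetrahydro-1H-xanthen-6-yl acetate, via exocyclic enol ether acid chloride 8 (not isolated)
Conditions: 7 (1.2 equiv), ZnCl2 (0.2 equiv, 1 M in Et2O), 2,6-di-tert-butyl-4-methylpyridine (2.4 equiv), CH2Cl2 (0.05 M), −20 °C → 40 °C
Reagents that add atoms: none
Why: Proposed new method: the ZnCl2-activated acid chloride 7 should be attacked by the enol ether carbon C3 of 6, and the 2-oxocarbenium ion should lose a methyl proton to the hindered pyridine to give the exocyclic enol ether 8, whose methylene carbon attacks the second acid chloride before the new oxocarbenium ion loses the C9a proton to leave the vinylogous ester 9. The closest known reaction type is the Effenberger cyclisation of malonyl dichlorides with alkyl or silyl enol ethers, extended here to an aryl enol ether (a 4H-chromene) and to a fused instead of a bridged product. Ring B is closed by a 6-exo-trig (enol-exo) C-acylation, helped by the gem-dimethyl group. No stereocentre is present in 9, and the C3 centre of 8 is transient and racemic. The step needs C-acylation at C3 first and at the former methyl carbon second: enol ether polarity makes C3 the only nucleophilic carbon of 6, the aryl ether oxygen can be neither acylated nor dealkylated so no pyranone can form, the quaternary carbon of 7 excludes a ketene, and under the non-enolising pyridine buffer the acetate-masked acetophenone of ring A should stay silent.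

Step 5
Reactants: 9 5-acetyl-8-methoxy-2,2-dimethyl-1,3-dioxo-2,3,4,9-tetrahydro-1H-xanthen-6-yl acetate
Product: 10 2-[(3-acetyl-2,4-dihydroxy-6-methoxyphenyl)methyl]-3-hydroxy-4,4-dimethylcyclohex-2-ene-1,5-dione
Conditions: 2 M aq. NaOH (6 equiv), THF, 0 °C → rt, argon; then 1 M HCl to pH 2
Reagents that add atoms: sodium hydroxide, [Na+].[OH-]; water, O (the new ring B oxygen)
Why: Addition–elimination hydrolysis of the aryl vinylogous ester (hydroxide adds to the enol ether carbon and the ring A phenoxide leaves) opens the pyran ring while the aryl acetate is saponified in the same pot, and the product sits as its stabilised trione enolate, which resists retro-Claisen cleavage, until acidification.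

Step 6
Reactants: 10 2-[(3-acetyl-2,4-dihydroxy-6-methoxyphenyl)methyl]-3-hydroxy-4,4-dimethylcyclohex-2-ene-1,5-dione
Product: 12 2-acetyl-6-[(3-acetyl-2,4-dihydroxy-6-methoxyphenyl)methyl]-3,5-dihydroxy-4,4-dimethylcyclohexa-2,5-dien-1-one (target), via ring B enol acetate 11 (not isolated)
Conditions: AcCl (1.05 equiv), Et3N (1.1 equiv), CH2Cl2, −20 °C; then DMAP (0.3 equiv), Et3N (1.5 equiv), rt; 1 M HCl work-up
Reagents that add atoms: acetyl chloride, CC(=O)Cl
Why: One equivalent of Et3N deprotonates only the acidic ring B vinylogous acid, acetyl chloride O-acetylates that enolate to 11, and DMAP then effects the known enol ester to 2-acyl-1,3-dione rearrangement (O-to-C acyl migration through an acetylpyridinium–enolate pair) at the one free ring B carbon, the acyl-trione anion being the thermodynamic sink.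

**Compound list**

1 | 2,6-dihydroxy-4-methoxyacetophenone | COc1cc(O)c(C(C)=O)c(O)c1 | starting material
2 | methyl vinyl ketone (but-3-en-2-one) | C=CC(C)=O | starting material
3 | 4-(3-acetyl-2,4-dihydroxy-6-methoxyphenyl)butan-2-one | COc1cc(O)c(C(C)=O)c(O)c1CCC(C)=O | intermediate (not isolated)
4 | rac-1-(7-hydroxy-2,5-dimethoxy-2-methyl-3,4-dihydro-2H-chromen-8-yl)ethanone | COc1cc(O)c(C(C)=O)c2OC(C)(OC)CCc12 | intermediate
5 | 1-(7-hydroxy-5-methoxy-2-methyl-4H-chromen-8-yl)ethanone | COc1cc(O)c(C(C)=O)c2OC(C)=CCc12 | intermediate
6 | 8-acetyl-5-methoxy-2-methyl-4H-chromen-7-yl acetate | COc1cc(OC(C)=O)c(C(C)=O)c2OC(C)=CCc12 | intermediate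
7 | dimethylmalonyl dichloride | CC(C)(C(=O)Cl)C(=O)Cl | starting material
8 | rac-3-(7-acetoxy-8-acetyl-5-methoxy-2-methylidene-3,4-dihydro-2H-chromen-3-yl)-2,2-dimethyl-3-oxopropanoyl chloride | COc1cc(OC(C)=O)c(C(C)=O)c2OC(=C)C(Cc12)C(=O)C(C)(C)C(=O)Cl | intermediate (not isolated)
9 | 5-acetyl-8-methoxy-2,2-dimethyl-1,3-dioxo-2,3,4,9-tetrahydro-1H-xanthen-6-yl acetate | COc1cc(OC(C)=O)c(C(C)=O)c2OC3=C(Cc12)C(=O)C(C)(C)C(=O)C3 | intermediate
10 | 2-[(3-acetyl-2,4-dihydroxy-6-methoxyphenyl)methyl]-3-hydroxy-4,4-dimethylcyclohex-2-ene-1,5-dione | COc1cc(O)c(C(C)=O)c(O)c1CC1=C(O)C(C)(C)C(=O)CC1=O | intermediate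
11 | 6-[(3-acetyl-2,4-dihydroxy-6-methoxyphenyl)methyl]-5-hydroxy-4,4-dimethyl-3-oxocyclohexa-1,5-dien-1-yl acetate | COc1cc(O)c(C(C)=O)c(O)c1CC1=C(O)C(C)(C)C(=O)C=C1OC(C)=O | intermediate (not isolated)
12 | 2-acetyl-6-[(3-acetyl-2,4-dihydroxy-6-methoxyphenyl)methyl]-3,5-dihydroxy-4,4-dimethylcyclohexa-2,5-dien-1-one | COc1cc(O)c(C(C)=O)c(O)c1CC1=C(O)C(C)(C)C(O)=C(C(C)=O)C1=O | target

**Totals**

Total step count: 6. Longest linear sequence: 6 steps (1 → 12).

**Steps most likely to fail**

Step 4 (key step, proposed new method). The first acylation may be slow, because an aryl enol ether is a weaker nucleophile than an alkyl one and the acid chloride is hindered. Proton loss after the first acylation may go toward C3 instead of the methyl group, which would give a conjugated, poorly nucleophilic isomer that stalls before ring closure. Intermolecular acylation may also lead to oligomers. Fallback by known chemistry, setting out from 1 and rejoining the route at 12: 1 is aminomethylated at the free ring carbon next to the methoxyl with dimethyl(methylidene)ammonium iodide (1 equiv, CH2Cl2, rt; Mannich reaction) to give 1-[3-[(dimethylamino)methyl]-2,6-dihydroxy-4-methoxyphenyl]ethanone F1. In parallel, commercial 2,4,6-trihydroxyacetophenone is C,C-dimethylated (NaOMe, MeI, MeOH) to 2-acetyl-3,5-dihydroxy-4,4-dimethylcyclohexa-2,5-dien-1-one (acetylfilicinic acid) F2. Heating F1 with F2 (dioxane, 90 °C) should expel dimethylamine to form the ring A ortho-quinone methide, which F2 traps at its one free ring carbon (Michael addition) to give 12 directly.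

Step 5. Hydroxide may attack the 2,2-dimethyl-1,3-dione carbonyls (retro-Claisen ring cleavage), the methylene bridge may fragment and scramble by base-induced retro-Michael reaction, and the opening may be slow because the substrate rests as an enolate. Fallback, setting out from 9 and rejoining at 10: treatment of 9 with pyrrolidine (3 equiv, THF, rt) should displace the ring A aryloxide by vinylogous transamination and remove the aryl acetate by aminolysis, giving 4-[(3-acetyl-2,4-dihydroxy-6-methoxyphenyl)methyl]-2,2-dimethyl-5-(pyrrolidin-1-yl)cyclohex-4-ene-1,3-dione F3. Hydrolysis of this enaminone with 1 M HCl in THF at 50 °C should give 10 without exposure to alkali.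

Step 6. The ring A phenols may be acetylated in competition with the ring B enolate, and the acyl migration may stop short of completion. Fallback, setting out from 10 and rejoining at 12: exhaustive acetylation (Ac2O, pyridine, DMAP) should give 3-acetyl-4-[(2-acetoxy-6-hydroxy-5,5-dimethyl-4-oxocyclohexa-1,6-dien-1-yl)methyl]-5-methoxy-1,3-phenylene diacetate F4. Et3N and DMAP (MeCN, rt) should then move the enol acetyl to carbon, giving the di-O-acetate of the target, 3-acetyl-4-[(3-acetyl-2,4-dihydroxy-5,5-dimethyl-6-oxocyclohexa-1,3-dien-1-yl)methyl]-5-methoxy-1,3-phenylene diacetate F5. Brief methanolysis (K2CO3, MeOH, 0 °C) should remove the two aryl acetates, while the C-acetyl trione is protected as its enolate, and give 12.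

**Further compounds**

F1 | step 4 | 1-[3-[(dimethylamino)methyl]-2,6-dihydroxy-4-methoxyphenyl]ethanone | COc1cc(O)c(C(C)=O)c(O)c1CN(C)C
F2 | step 4 | 2-acetyl-3,5-dihydroxy-4,4-dimethylcyclohexa-2,5-dien-1-one | CC(=O)C1=C(O)C=C(O)C(C)(C)C1=O
F3 | step 5 | 4-[(3-acetyl-2,4-dihydroxy-6-methoxyphenyl)methyl]-2,2-dimethyl-5-(pyrrolidin-1-yl)cyclohex-4-ene-1,3-dione | COc1cc(O)c(C(C)=O)c(O)c1CC1=C(N2CCCC2)CC(=O)C(C)(C)C1=O
F4 | step 6 | 3-acetyl-4-[(2-acetoxy-6-hydroxy-5,5-dimethyl-4-oxocyclohexa-1,6-dien-1-yl)methyl]-5-methoxy-1,3-phenylene diacetate | COc1cc(OC(C)=O)c(C(C)=O)c(OC(C)=O)c1CC1=C(O)C(C)(C)C(=O)C=C1OC(C)=O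
F5 | step 6 | 3-acetyl-4-[(3-acetyl-2,4-dihydroxy-5,5-dimethyl-6-oxocyclohexa-1,3-dien-1-yl)methyl]-5-methoxy-1,3-phenylene diacetate | COc1cc(OC(C)=O)c(C(C)=O)c(OC(C)=O)c1CC1=C(O)C(C)(C)C(O)=C(C(C)=O)C1=O
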